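All constants are invented; no experiment stands behind them.

Every D charged stays among D, Q, Z, E and X, and each Z made costs one G and each X two, so the G spent equals Z plus twice X.

| flask | D | G | time |
|---|---|---|---|
| winter | 0.027 M | 0.0490 M | 20 min |
| spring | 0.027 M | 0.0730 M | 20 min |
| autumn | 0.027 M | 0.110 M | 20 min |

    D ⇌ Q (K1 = 0.85, k1 = 0.0092 s⁻¹)
    E ⇌ Z, rate k2*(cs2 - [Z]) while solid is left; crystals form when [Z] > cs2 (cs2 = 26 mM, k2 = 0.069 s⁻¹)
    D + G → Z + L (k3 = 0.018 L mol⁻¹ s⁻¹)
    G + Z → X + L (k4 = 0.030 L mol⁻¹ s⁻¹)

- amounts and yields of Z count E too
- given per volume of solution although it is solid: E
- run time (winter): 20 min

- which of these there is most of at the end, counted by the D in it, winter (X / D / Z)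
- which of these there is most of at the end, counted by the D in it, spring (X / D / Z)
- which of these there is most of at the end, counted by the D in it, autumn (X / D / Z)
- how much there is at the end of the one of these that leads, in percent of the D charged: winter
- how much there is at the end of the one of these that leads, in percent of the D charged: spring
- how much there is at the end of the one of these that leads, in percent of the D charged: autumn

You asked for a quick number, and your hunch was to hold G at its charge, the pseudo-first-order shortcut. We start there and let the balance correct it.

Step 1, counted by its forward rate alone, has a half-life of 1.3 min, shorter than the 13 min of step 3 alone with winter's charges and than the run of 20 min. So we hold D and Q in equilibrium, with free D at 54.1% of their pool. The pool then falls at k3 times that share times G, and dissolved Z goes at k4 times G. Both run on one clock, and their ratio is a selectivity factor of 0.324. Dissolved Z then peaks at 18.9% of the D charged, or 5.10 mM, less than the solubility of 26 mM, so we expect no crystals.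

At full charge, winter's k4 times G times time reads 1.76. The pool left is e to the minus factor times clock. Z is the factor over one minus the factor, times the pool less e to the minus clock. X takes the remainder. By the balance, those amounts spend 37.6% of winter's G, so we take mean G as the charge less half of that spend. Winter then reads 1.43: k4 times mean G times time, the G clock.

It gives winter free D 34.0% and X 18.5%. The same steps give spring a clock of 2.15, with D 26.9% and X 32.0%. Autumn reads 3.32, with D 18.4% and X 51.3%. Even at its reckoned peak, Z stands below these reckoned leaders.

The forecast says D at 32.5% in winter (29% to 36%), X at 35% in spring (31% to 39%), and X at 52% in autumn (47% to 57%). Its estimate “leaves free D ahead at the lowest G”. It names our leaders, but its winter figure is lower than ours and its spring figure higher.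

The flask gives D at 32.8% in winter, X at 33.4% in spring and X at 51.8% in autumn, the leaders forecast. Winter ends with 67.9% of its G free. Put that reading in place of our reckoned spend, and winter's clock moves from 1.43 to 1.48, which gives free D 33.5%.

Take one more flask like winter, but with 0.083 M of G. Its clock reads 2.46, later than winter's, and gives D 24.4% and X 37.4%. The computed flask holds D 23.3% and X 38.8%, so X leads there.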